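The target is cut at the two bonds flanking its only stereocentres, C7 (aryl carbinol) and C8 (methine bearing C9H2O and allylic C9′H2): C7–aryl, to the 3,4-dimethoxyphenyl ring, and C8–C9′, to the 4-methoxycinnamyl chain. The remaining C7–C8–C9 unit becomes an E-alkenyl pinacol boronate with O9 silylated. The key step exploits this vicinal pair sitting where three fragments join: the lithium ate complex from the boronate and 3,4-dimethoxyphenyllithium is allylated at C8 by a chiral cinnamylpalladium cation as the aryl group migrates from boron to C7, creating two C–C bonds and both stereocentres at once. C–B oxidation, desilylation, Mitsunobu esterification with a Z-configured silyloxymethylbutenoic acid and final desilylation finish the route.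

Key step: step 3

Assumption: the sense of face selection of the chiral ligand in this new reaction cannot be predicted, so the ligand is the enantiomer of MandyPhos-type 1,1′-bis[bis(4-methoxy-3,5-dimethylphenyl)phosphino]-2,2′-bis[α-(dimethylamino)benzyl]ferrocene (C64H74FeN2O4P2) that a screen shows to be the one leading to 7S,8R.

Step 1
Reactants: 1 tert-butyldimethyl(prop-2-yn-1-yloxy)silane
Product: 2 (E)-tert-butyldimethyl{[3-(4,4,5,5-tetramethyl-1,3,2-dioxaborolan-2-yl)prop-2-en-1-yl]oxy}silane
Conditions: HBpin (1.1 equiv), Cp2ZrHCl (5 mol%), Et3N (10 mol%), neat, 60 °C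
Reagents that add atoms: pinacolborane, [H]B1OC(C)(C)C(C)(C)O1
Why: Zirconocene-catalysed alkyne hydroboration (hydrozirconation, then zirconium-to-boron exchange) is a syn addition that places boron on the terminal carbon, so the E alkenyl boronate should form from the catalogue silyl ether 1 without touching the Si–O bond.

Step 2
Reactants: 3 (E)-3-(4-methoxyphenyl)prop-2-en-1-ol
Product: 4 (E)-3-(4-methoxyphenyl)prop-2-en-1-yl methyl carbonate
Conditions: ClCO2Me, pyridine, CH2Cl2, 0 °C
Reagents that add atoms: methyl chloroformate, COC(=O)Cl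
Why: O-Acylation of a primary allylic alcohol by a chloroformate under pyridine buffering keeps the ionisation-prone 4-methoxycinnamyl system away from acid and leaves the E alkene untouched.

Step 3
Reactants: 5 4-bromo-1,2-dimethoxybenzene; 2 (E)-alkenyl pinacol boronate; 4 (E)-4-methoxycinnamyl methyl carbonate
Product: 8 tert-butyl{[(2S,3S)-3-(3,4-dimethoxyphenyl)-2-[(E)-3-(4-methoxyphenyl)prop-2-en-1-yl]-3-(4,4,5,5-tetramethyl-1,3,2-dioxaborolan-2-yl)propyl]oxy}dimethylsilane (benzylic pinacol boronate at C7; TBS ether at C9), via 3,4-dimethoxyphenyllithium 6 (not isolated), via lithium boron ate complex 7 (not isolated)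
Conditions: 5 (1.25 equiv), n-BuLi (1.2 equiv), THF, −78 °C; 2 (1.2 equiv), −78 °C to rt; volatiles removed in vacuo; 4 (1.0 equiv), Pd2(dba)3 (2.5 mol%), MandyPhos-type bisphosphine C64H74FeN2O4P2 (6 mol%, the enantiomer that delivers 8), THF, rt to 40 °C; H2O work-up
Reagents that add atoms: none
Why: Proposed new method: bromine–lithium exchange gives 6, which adds to the vacant boron orbital of 2 to form ate complex 7, while zerovalent palladium (from Pd2(dba)3 and the bisphosphine) ionises carbonate 4 to a chelated cationic η3-(4-methoxycinnamyl)palladium complex (divalent palladium); the enamine-like C7=C8 bond of 7 should then attack the unsubstituted allyl terminus through C8 and, in concert and antiperiplanar to the new C8–C9′ bond, the 3,4-dimethoxyphenyl group should move from boron to C7, returning zerovalent palladium. The closest known reactions are the palladium-induced 1,2-metallate shift of alkenylboron ate complexes with aryl or alkenyl triflates (conjunctive cross-coupling) and the allylation of such ate complexes by π-allyl metal electrophiles, but a linear, enantioselective cinnamylation of a β-substituted alkenyl boronate has not been shown. No ring is closed. The relative configuration of C7 and C8 follows from stereospecific anti addition of aryl and allyl across the E alkene, which can give only the 7S,8S boronate (the spatial arrangement of the 7S,8R pair of the target, the C8 descriptor differing only because boron ranks below oxygen) or its mirror image, and the choice between the two rests on the chiral bisphosphine, whose pocket must tell the alkene faces apart by the position of the CH2OTBS group. The step also needs attack at the CH2 end of the allyl unit with the E styrene kept, which the aryl-substituted syn-allyl complex secures, and it needs the metallate shift to outrun direct transfer of aryl or alkenyl from boron to palladium, which the coordinatively saturated chelated allyl cation and the bromide-free ate complex (n-BuLi leaves only BuBr, removed with the solvent) are meant to ensure, while the silyl ether at C9, a poor leaving group, blocks an SN2′-type migration with loss of the C9 oxygen.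

Step 4
Reactants: 8 benzylic pinacol boronate
Product: 9 (1S,2R,4E)-2-{[(tert-butyldimethylsilyl)oxy]methyl}-1-(3,4-dimethoxyphenyl)-5-(4-methoxyphenyl)pent-4-en-1-ol
Conditions: 30% aq. H2O2, 3 M aq. NaOH, THF, 0 °C to rt
Reagents that add atoms: hydrogen peroxide, OO
Why: In the alkaline hydroperoxide oxidation of a boronic ester C7 migrates from boron to oxygen with retention, so the 7S carbinol should form (C8 now reads R with unchanged geometry), while the silyl ether and the electron-rich alkene are inert to basic peroxide.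

Step 5
Reactants: 9 C9 silyl ether with free C7 hydroxyl
Product: 10 (1S,2R)-1-(3,4-dimethoxyphenyl)-2-[(E)-3-(4-methoxyphenyl)prop-2-en-1-yl]propane-1,3-diol
Conditions: Bu4NF, THF, 0 °C to rt; H2O work-up
Reagents that add atoms: none
Why: Fluoride-driven cleavage of the Si–O bond is non-acidic, which matters because the electron-rich benzylic carbinol at C7 would ionise under acid.

Step 6
Reactants: 11 (E)-but-2-enal (crotonaldehyde)
Product: 12 (Z)-2-iodobut-2-enal
Conditions: I2, K2CO3, DMAP (20 mol%), THF/H2O 1:1, rt
Reagents that add atoms: iodine, [I][I]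
Why: Nucleophile-catalysed α-iodination of an enal (conjugate addition of DMAP, iodination of the enolate, E1cB loss of DMAP) should give the thermodynamic Z isomer, with methyl trans to the formyl group and cis to iodine.

Step 7
Reactants: 12 (Z)-2-iodobut-2-enal
Product: 13 (Z)-2-iodobut-2-en-1-ol
Conditions: NaBH4, THF/H2O 9:1, 0 °C
Reagents that add atoms: none
Why: Borohydride 1,2-reduction of the aldehyde leaves the alkenyl iodide and the alkene geometry untouched at 0 °C.

Step 8
Reactants: 13 (Z)-2-iodobut-2-en-1-ol
Product: 14 (Z)-tert-butyl[(2-iodobut-2-en-1-yl)oxy]dimethylsilane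
Conditions: TBSCl, imidazole, CH2Cl2, rt
Reagents that add atoms: tert-butyldimethylsilyl chloride, CC(C)(C)[Si](C)(C)Cl
Why: Silylation of a primary allylic alcohol with imidazole as base and nucleophilic catalyst is routine and does not affect the alkenyl iodide.

Step 9
Reactants: 14 (Z)-alkenyl iodide silyl ether
Product: 16 (Z)-2-{[(tert-butyldimethylsilyl)oxy]methyl}but-2-enoic acid, via alkenyllithium 15 (not isolated)
Conditions: t-BuLi (2.1 equiv), Et2O, −78 °C; CO2 (dry gas), −78 °C to 0 °C; cold 0.5 M HCl to pH 3
Reagents that add atoms: carbon dioxide, O=C=O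
Why: Iodine–lithium exchange on an alkenyl iodide and carboxylation of the alkenyllithium both proceed with retention at the sp2 carbon, so the carboxyl group should end up cis to the methyl group (Z acid), and holding −78 °C suppresses oxygen-to-carbon silyl migration and loss of silyloxide.

Step 10
Reactants: 10 (1S,2R)-diol; 16 (Z)-silyloxymethylbutenoic acid
Product: 17 (2R,3S)-3-(3,4-dimethoxyphenyl)-3-hydroxy-2-[(E)-3-(4-methoxyphenyl)prop-2-en-1-yl]propyl (Z)-2-{[(tert-butyldimethylsilyl)oxy]methyl}but-2-enoate
Conditions: 16 (1.05 equiv), PPh3 (1.1 equiv), DIAD (1.1 equiv, slow addition), THF, 0 °C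
Reagents that add atoms: none
Why: In the Mitsunobu esterification the carboxylate displaces the oxyphosphonium of the less hindered primary C9 hydroxyl (no stereocentre there), which should leave the C7 carbinol free and, because the acid is never activated as an acyl donor, keep the Z butenoate from isomerising.

Step 11
Reactants: 17 silyl-protected ester
Product: 18 (2R,3S)-3-(3,4-dimethoxyphenyl)-3-hydroxy-2-[(E)-3-(4-methoxyphenyl)prop-2-en-1-yl]propyl (Z)-2-(hydroxymethyl)but-2-enoate (CNP0280662.1)
Conditions: HF·pyridine, pyridine, THF, 0 °C to rt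
Reagents that add atoms: none
Why: Pyridine-buffered HF cleaves the primary allylic silyl ether without the basic conditions that would promote acyl migration from O9 to O7 and without acid strong enough to ionise the C7 carbinol.

Compound list
1 | tert-butyldimethyl(prop-2-yn-1-yloxy)silane | C#CCO[Si](C)(C)C(C)(C)C | starting material
2 | (E)-tert-butyldimethyl{[3-(4,4,5,5-tetramethyl-1,3,2-dioxaborolan-2-yl)prop-2-en-1-yl]oxy}silane | CC(C)(C)[Si](C)(C)OC/C=C/B1OC(C)(C)C(C)(C)O1 | intermediate
3 | (E)-3-(4-methoxyphenyl)prop-2-en-1-ol | COc1ccc(/C=C/CO)cc1 | starting material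
4 | (E)-3-(4-methoxyphenyl)prop-2-en-1-yl methyl carbonate | COC(=O)OC/C=C/c1ccc(OC)cc1 | intermediate
5 | 4-bromo-1,2-dimethoxybenzene | COc1ccc(Br)cc1OC | starting material
6 | 3,4-dimethoxyphenyllithium | [Li]c1ccc(OC)c(OC)c1 | intermediate
7 | lithium (3,4-dimethoxyphenyl)[(E)-3-(tert-butyldimethylsilyloxy)prop-1-en-1-yl](pinacolato)borate | [Li+].COc1ccc(cc1OC)[B-]1(/C=C/CO[Si](C)(C)C(C)(C)C)OC(C)(C)C(C)(C)O1 | intermediate
8 | tert-butyl{[(2S,3S)-3-(3,4-dimethoxyphenyl)-2-[(E)-3-(4-methoxyphenyl)prop-2-en-1-yl]-3-(4,4,5,5-tetramethyl-1,3,2-dioxaborolan-2-yl)propyl]oxy}dimethylsilane | CC(C)(C)[Si](C)(C)OC[C@@H](C/C=C/c1ccc(OC)cc1)[C@H](B1OC(C)(C)C(C)(C)O1)c1ccc(OC)c(OC)c1 | intermediate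
9 | (1S,2R,4E)-2-{[(tert-butyldimethylsilyl)oxy]methyl}-1-(3,4-dimethoxyphenyl)-5-(4-methoxyphenyl)pent-4-en-1-ol | CC(C)(C)[Si](C)(C)OC[C@@H](C/C=C/c1ccc(OC)cc1)[C@H](O)c1ccc(OC)c(OC)c1 | intermediate
10 | (1S,2R)-1-(3,4-dimethoxyphenyl)-2-[(E)-3-(4-methoxyphenyl)prop-2-en-1-yl]propane-1,3-diol | OC[C@@H](C/C=C/c1ccc(OC)cc1)[C@H](O)c1ccc(OC)c(OC)c1 | intermediate
11 | (E)-but-2-enal (crotonaldehyde) | C/C=C/C=O | starting material
12 | (Z)-2-iodobut-2-enal | C/C=C(\I)C=O | intermediate
13 | (Z)-2-iodobut-2-en-1-ol | C/C=C(\I)CO | intermediate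
14 | (Z)-tert-butyl[(2-iodobut-2-en-1-yl)oxy]dimethylsilane | C/C=C(\I)CO[Si](C)(C)C(C)(C)C | intermediate
15 | 2-lithio analogue of 14 (lithium in place of iodine, geometry retained) | C/C=C(\[Li])CO[Si](C)(C)C(C)(C)C | intermediate
16 | (Z)-2-{[(tert-butyldimethylsilyl)oxy]methyl}but-2-enoic acid | C/C=C(/CO[Si](C)(C)C(C)(C)C)C(=O)O | intermediate
17 | (2R,3S)-3-(3,4-dimethoxyphenyl)-3-hydroxy-2-[(E)-3-(4-methoxyphenyl)prop-2-en-1-yl]propyl (Z)-2-{[(tert-butyldimethylsilyl)oxy]methyl}but-2-enoate | C/C=C(/CO[Si](C)(C)C(C)(C)C)C(=O)OC[C@@H](C/C=C/c1ccc(OC)cc1)[C@H](O)c1ccc(OC)c(OC)c1 | intermediate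
18 | (2R,3S)-3-(3,4-dimethoxyphenyl)-3-hydroxy-2-[(E)-3-(4-methoxyphenyl)prop-2-en-1-yl]propyl (Z)-2-(hydroxymethyl)but-2-enoate | C/C=C(/CO)C(=O)OC[C@@H](C/C=C/c1ccc(OC)cc1)[C@H](O)c1ccc(OC)c(OC)c1 | target

Total step count: 11
Longest linear sequence: 6 steps (steps 1, 3, 4, 5, 10, 11; the acid arm, steps 6 to 11, is equally long)

Steps most likely to fail

Step 3. The catalyst may distinguish the two alkene faces poorly, or transfer of the aryl or alkenyl group from boron to palladium may overtake the metallate shift and give plain allyl–aryl or allyl–alkenyl coupling. The fallback uses known chemistry, sets out from 4 and rejoins the route at 10. Tsuji–Trost alkylation of dimethyl malonate with 4 (Pd(PPh3)4, THF, rt) should give dimethyl 2-[(E)-3-(4-methoxyphenyl)prop-2-en-1-yl]malonate F1. Saponification and thermal decarboxylation (KOH, aq. EtOH; cold dilute HCl; pyridine, reflux) should give (E)-5-(4-methoxyphenyl)pent-4-enoic acid F2. Its pivaloyl mixed anhydride (PivCl, Et3N, THF, −20 °C) should acylate (S)-4-benzyloxazolidin-2-one (LiCl, rt) to give (S)-4-benzyl-3-[(E)-5-(4-methoxyphenyl)pent-4-enoyl]oxazolidin-2-one F3. The Z boron enolate of F3 (Bu2BOTf, i-Pr2NEt, CH2Cl2, 0 °C) should add to commercial 3,4-dimethoxybenzaldehyde at −78 °C in an Evans syn aldol reaction to give the (2′S,3′S) aldol adduct F4, which has the same spatial arrangement at C7 and C8 as the target. Reductive removal of the auxiliary (LiBH4, THF/MeOH, 0 °C) should then give diol 10.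

Step 10. The betaine may activate the benzylic C7 hydroxyl in competition with C9, which would cost regioselectivity and could cause substitution or elimination at C7. The fallback sets out from 9 and rejoins the route at 18. Silylation of the C7 hydroxyl (TBSOTf, 2,6-lutidine, CH2Cl2, −78 °C) should give the bis-silyl ether F5. Selective cleavage of the primary silyl ether (HF·pyridine, pyridine, THF, 0 °C) should give the primary alcohol F6. With only one free hydroxyl left, Mitsunobu esterification of F6 with 16 (PPh3, DIAD, THF, 0 °C) should give the doubly silylated ester F7. Removal of both silyl groups (HF·pyridine, THF, rt) should give 18.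

Step 9. The alkenyllithium may undergo oxygen-to-carbon silyl migration or lose silyloxide before it is carboxylated. The fallback sets out from 14 and rejoins the route at 16. Palladium-catalysed methoxycarbonylation (CO 1 atm, MeOH, Et3N, PdCl2(PPh3)2, DMF, 50 °C) should give, with retention of geometry, methyl (Z)-2-{[(tert-butyldimethylsilyl)oxy]methyl}but-2-enoate F8. Saponification (LiOH, THF/H2O, rt; acidified to pH 3 to 4) should give 16.

Further compounds
F1 | step 3 | dimethyl 2-[(E)-3-(4-methoxyphenyl)prop-2-en-1-yl]malonate | COC(=O)C(C/C=C/c1ccc(OC)cc1)C(=O)OC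
F2 | step 3 | (E)-5-(4-methoxyphenyl)pent-4-enoic acid | OC(=O)CC/C=C/c1ccc(OC)cc1
F3 | step 3 | (S)-4-benzyl-3-[(E)-5-(4-methoxyphenyl)pent-4-enoyl]oxazolidin-2-one | O=C(CC/C=C/c1ccc(OC)cc1)N1C(=O)OC[C@@H]1Cc1ccccc1
F4 | step 3 | (S)-4-benzyl-3-{(2S,4E)-2-[(S)-(3,4-dimethoxyphenyl)(hydroxy)methyl]-5-(4-methoxyphenyl)pent-4-enoyl}oxazolidin-2-one | O=C(N1C(=O)OC[C@@H]1Cc1ccccc1)[C@@H](C/C=C/c1ccc(OC)cc1)[C@H](O)c1ccc(OC)c(OC)c1
F5 | step 10 | bis(tert-butyldimethylsilyl) ether of diol 10 (O7 and O9 silylated) | CC(C)(C)[Si](C)(C)OC[C@@H](C/C=C/c1ccc(OC)cc1)[C@H](O[Si](C)(C)C(C)(C)C)c1ccc(OC)c(OC)c1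
F6 | step 10 | (2R,3S)-3-[(tert-butyldimethylsilyl)oxy]-3-(3,4-dimethoxyphenyl)-2-[(E)-3-(4-methoxyphenyl)prop-2-en-1-yl]propan-1-ol | OC[C@@H](C/C=C/c1ccc(OC)cc1)[C@H](O[Si](C)(C)C(C)(C)C)c1ccc(OC)c(OC)c1
F7 | step 10 | O7-silylated analogue of ester 17 | C/C=C(/CO[Si](C)(C)C(C)(C)C)C(=O)OC[C@@H](C/C=C/c1ccc(OC)cc1)[C@H](O[Si](C)(C)C(C)(C)C)c1ccc(OC)c(OC)c1
F8 | step 9 | methyl (Z)-2-{[(tert-butyldimethylsilyl)oxy]methyl}but-2-enoate | C/C=C(/CO[Si](C)(C)C(C)(C)C)C(=O)OC
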